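**Plan**

1. Retrosynthetic cuts, in order: the N-Boc group; the aryl–vinyl bond of the ferulate (guaiacol ring carbon para to the phenolic OH to the enoate β-carbon), giving 4-iodo-2-methoxyphenol and the C3 acrylate; the acrylate C–O bond; the methyl ketone (back to a terminal alkene); the ring N–C6 and C6–H bonds (back to an acyclic δ-Boc-amino ketone); the C6–chain bond (lactam plus C12 Grignard reagent); the C3–C4 bond (alanine Weinreb amide plus butenyl Grignard reagent).
2. Forward order: L-alanine amide, then the C2–C7 chain, C3 carbinol, ozonolysis and oxidation to the N-Boc lactam, C12 chain joined by lactam opening, piperidine ring (the only ring made) closed by N-acyliminium formation and hydride delivery, Wacker ketone, acrylate, aryl ring joined, Boc removed.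
3. Stereochemistry: C2 comes from L-alanine; C3 from chelation-controlled ketone reduction (anti to nitrogen); C6 from axial hydride attack on the N-Boc iminium ion whose C2 methyl is held axial by allylic strain (2,6-trans); the E alkene from syn insertion and syn β-hydride elimination.
4. Enabling feature: the ferulate hangs on the ring C3 oxygen, so it can be carried as an acrylate whose terminal CH2 is the one electron-poor alkene carbon of the molecule, while the guaiacol ring offers a single C–I bond para to its free OH. Palladium joins exactly these two carbons without phenol protection; the helpers are the iodine (lost in the event) and the N-Boc group (removed in the last step).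

Key step: step 11

Assumption: the configuration is taken exactly as drawn, (2S,3R,6S), so the C2 methyl is trans to both the C3 oxygen and the C6 chain; 2 (THF solution) and 9 are treated as catalogue materials.

**Route**

Step 1
Reactants: 1 N-Boc-L-alanine N-methoxy-N-methylamide; 2 but-3-en-1-ylmagnesium bromide
Product: 3 tert-butyl N-[(2S)-3-oxohept-6-en-2-yl]carbamate
Conditions: 2 (2.5 equiv), THF, −20 → 0 °C; aq. NH4Cl
Reagents that add atoms: none
Why: Weinreb ketone synthesis, in which the first equivalent of Grignard reagent deprotonates the carbamate N–H and the second adds to the amide to give a stable magnesium chelate that collapses to the ketone only on work-up, so over-addition and racemization of the alanine stereocentre (future C2) should be avoided.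

Step 2
Reactants: 3 tert-butyl N-[(2S)-3-oxohept-6-en-2-yl]carbamate
Product: 4 tert-butyl N-[(2S,3R)-3-hydroxyhept-6-en-2-yl]carbamate
Conditions: LiAlH(OtBu)3, EtOH, −78 °C
Reagents that add atoms: none
Why: Chelation-controlled hydride reduction of an N-Boc α-amino ketone (Cram chelate model), in which the metal bridges the carbamate and the ketone oxygen and hydride enters from the side of the α-hydrogen, which should set the new carbinol centre (3R) anti to nitrogen.

Step 3
Reactants: 4 tert-butyl N-[(2S,3R)-3-hydroxyhept-6-en-2-yl]carbamate
Product: 5 tert-butyl N-[(2S,3R)-3-[(tert-butyldimethylsilyl)oxy]hept-6-en-2-yl]carbamate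
Conditions: TBSCl, imidazole, DMF, rt
Reagents that add atoms: tert-butyldimethylsilyl chloride (TBSCl), C[Si](C)(Cl)C(C)(C)C
Why: Imidazole-promoted silylation of the secondary alcohol under neutral conditions, which blocks the hydroxyl so that it cannot form a five-membered lactol or hemiketal in steps 4 to 7 and avoids the alkoxide that could attack the Boc carbonyl.

Step 4
Reactants: 5 tert-butyl N-[(2S,3R)-3-[(tert-butyldimethylsilyl)oxy]hept-6-en-2-yl]carbamate
Product: 7 tert-butyl (2S,3R)-3-[(tert-butyldimethylsilyl)oxy]-6-hydroxy-2-methylpiperidine-1-carboxylate (both C6 epimers), via open-chain aldehyde 6 (not isolated)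
Conditions: O3, CH2Cl2, −78 °C; then PPh3, −78 °C → rt
Reagents that add atoms: ozone, [O-][O+]=O
Why: Ozonolysis with reductive work-up cleaves the only C=C bond, and the δ-carbamoyl aldehyde closes onto the carbamate nitrogen to the six-membered N,O-hemiaminal, whose new centre is of no consequence because it is oxidized in the next step.

Step 5
Reactants: 7 tert-butyl (2S,3R)-3-[(tert-butyldimethylsilyl)oxy]-6-hydroxy-2-methylpiperidine-1-carboxylate
Product: 8 tert-butyl (2S,3R)-3-[(tert-butyldimethylsilyl)oxy]-2-methyl-6-oxopiperidine-1-carboxylate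
Conditions: (n-Pr4N)RuO4 (5 mol %), N-methylmorpholine N-oxide, 4 Å MS, CH2Cl2, rt
Reagents that add atoms: none
Why: Ley–Griffith oxidation of the lactol-type hemiaminal to the N-Boc lactam under neutral anhydrous conditions that should leave the silyl ether, the carbamate and both stereocentres untouched.

Step 6
Reactants: 8 tert-butyl (2S,3R)-3-[(tert-butyldimethylsilyl)oxy]-2-methyl-6-oxopiperidine-1-carboxylate; 9 12-bromododec-1-ene
Product: 11 tert-butyl N-[(2S,3R)-3-[(tert-butyldimethylsilyl)oxy]-6-oxooctadec-17-en-2-yl]carbamate, via dodec-11-en-1-ylmagnesium bromide 10 (not isolated)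
Conditions: 9, Mg, THF, rt → 40 °C; then 8, THF, −78 → −40 °C; aq. NH4Cl
Reagents that add atoms: none
Why: Grignard addition to an N-Boc lactam, whose ring carbonyl is ketone-like because of the Boc group and whose tetrahedral adduct opens to the carbamate anion, so a single addition should give the acyclic δ-(Boc-amino) ketone carrying the whole C12 chain.

Step 7
Reactants: 11 tert-butyl N-[(2S,3R)-3-[(tert-butyldimethylsilyl)oxy]-6-oxooctadec-17-en-2-yl]carbamate
Product: 13 tert-butyl (2S,3R,6S)-3-[(tert-butyldimethylsilyl)oxy]-6-(dodec-11-en-1-yl)-2-methylpiperidine-1-carboxylate, via cyclic N-Boc iminium ion 12 (not isolated)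
Conditions: Et3SiH, BF3·OEt2, CH2Cl2, −78 → −30 °C
Reagents that add atoms: none
Why: N-acyliminium ion reduction (ionic hydrogenation), in which BF3 drives 6-exo attack of the carbamate nitrogen on the ketone and loss of water, allylic 1,3-strain with the Boc group holds the C2 methyl pseudoaxial (the trans C3 silyloxy group is then pseudoaxial on the other face), and axial delivery of hydride to C6 through a chair-like transition state on the methyl face should place the chain trans to the methyl and cis to the C3 oxygen (6S).

Step 8
Reactants: 13 tert-butyl (2S,3R,6S)-3-[(tert-butyldimethylsilyl)oxy]-6-(dodec-11-en-1-yl)-2-methylpiperidine-1-carboxylate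
Product: 14 tert-butyl (2S,3R,6S)-3-[(tert-butyldimethylsilyl)oxy]-2-methyl-6-(11-oxododecyl)piperidine-1-carboxylate
Conditions: PdCl2 (10 mol %), CuCl, O2 (1 atm), DMF/H2O (7:1), rt
Reagents that add atoms: water, O
Why: Tsuji–Wacker oxidation, in which Markovnikov hydroxypalladation of the terminal alkene and β-hydride elimination should give the methyl ketone without touching the carbamate, the silyl ether or the stereocentres.

Step 9
Reactants: 14 tert-butyl (2S,3R,6S)-3-[(tert-butyldimethylsilyl)oxy]-2-methyl-6-(11-oxododecyl)piperidine-1-carboxylate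
Product: 15 tert-butyl (2S,3R,6S)-3-hydroxy-2-methyl-6-(11-oxododecyl)piperidine-1-carboxylate
Conditions: n-Bu4NF, THF, 0 °C → rt
Reagents that add atoms: none
Why: Fluoride-mediated desilylation driven by the strong Si–F bond, to which the Boc group and the ketone are inert and which leaves the C3 configuration unchanged.

Step 10
Reactants: 15 tert-butyl (2S,3R,6S)-3-hydroxy-2-methyl-6-(11-oxododecyl)piperidine-1-carboxylate; 16 prop-2-enoyl chloride
Product: 17 tert-butyl (2S,3R,6S)-2-methyl-6-(11-oxododecyl)-3-(prop-2-enoyloxy)piperidine-1-carboxylate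
Conditions: 16, Et3N, DMAP (cat.), CH2Cl2, −20 → 0 °C
Reagents that add atoms: none
Why: DMAP-catalysed acylation of the secondary alcohol with an acid chloride, in which the carbamate blocks nitrogen so that only oxygen is acylated, with retention at C3.

Step 11
Reactants: 17 tert-butyl (2S,3R,6S)-2-methyl-6-(11-oxododecyl)-3-(prop-2-enoyloxy)piperidine-1-carboxylate; 18 4-iodo-2-methoxyphenol
Product: 19 tert-butyl (2S,3R,6S)-3-{[(2E)-3-(4-hydroxy-3-methoxyphenyl)prop-2-enoyl]oxy}-2-methyl-6-(11-oxododecyl)piperidine-1-carboxylate
Conditions: Pd(OAc)2 (5 mol %), n-Bu4NCl, NaHCO3, DMF, 70 °C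
Reagents that add atoms: none
Why: Mizoroki–Heck reaction: zerovalent palladium formed in situ from Pd(OAc)2 and stabilized by n-Bu4NCl inserts into the C–I bond of 18, the arylpalladium species adds syn across the acrylate C=C of 17 with the aryl group going to the terminal CH2, and syn β-hydride elimination from the rotamer with aryl and ester anti gives the (E)-cinnamate, after which NaHCO3 takes up HI and returns zerovalent palladium. The closest known reaction type is the ligand-free, phase-transfer Heck arylation of acrylate esters with unprotected iodophenols. No ring is closed and no stereocentre is created; the three ring stereocentres are remote from the reacting alkene and are not epimerizable under bicarbonate. The selectivities needed are arene regiochemistry (fixed by iodine para to the phenolic OH), alkene regiochemistry (fixed by the polarization and the unhindered terminus of the acrylate), E geometry (fixed by the syn-insertion and syn-elimination sequence) and chemoselectivity, which the Boc group (no aza-Michael addition or N-arylation), the weak base (no phenol O-arylation, oxa-Michael addition or ketone α-arylation) and the absence of any other alkene or halide should secure.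

Step 12
Reactants: 19 tert-butyl (2S,3R,6S)-3-{[(2E)-3-(4-hydroxy-3-methoxyphenyl)prop-2-enoyl]oxy}-2-methyl-6-(11-oxododecyl)piperidine-1-carboxylate
Product: 20 (2S,3R,6S)-2-methyl-6-(11-oxododecyl)piperidin-3-yl (2E)-3-(4-hydroxy-3-methoxyphenyl)prop-2-enoate
Conditions: CF3CO2H, CH2Cl2, 0 °C; aq. NaHCO3
Reagents that add atoms: none
Why: Acidolytic Boc cleavage (loss of the tert-butyl cation, then decarboxylation), which the cinnamate ester, phenol, ketone and stereocentres should survive, the free base being released on bicarbonate work-up.

**Compound list**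

1 | tert-butyl N-[(2S)-1-[methoxy(methyl)amino]-1-oxopropan-2-yl]carbamate (N-Boc-L-alanine N-methoxy-N-methylamide) | C[C@H](NC(=O)OC(C)(C)C)C(=O)N(C)OC | starting material
2 | but-3-en-1-ylmagnesium bromide | C=CCC[Mg]Br | starting material
3 | tert-butyl N-[(2S)-3-oxohept-6-en-2-yl]carbamate | C[C@H](NC(=O)OC(C)(C)C)C(=O)CCC=C | intermediate
4 | tert-butyl N-[(2S,3R)-3-hydroxyhept-6-en-2-yl]carbamate | C[C@H](NC(=O)OC(C)(C)C)[C@H](O)CCC=C | intermediate
5 | tert-butyl N-[(2S,3R)-3-[(tert-butyldimethylsilyl)oxy]hept-6-en-2-yl]carbamate | C[C@H](NC(=O)OC(C)(C)C)[C@H](O[Si](C)(C)C(C)(C)C)CCC=C | intermediate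
6 | tert-butyl N-[(2S,3R)-3-[(tert-butyldimethylsilyl)oxy]-6-oxohexan-2-yl]carbamate | C[C@H](NC(=O)OC(C)(C)C)[C@H](O[Si](C)(C)C(C)(C)C)CCC=O | intermediate (not isolated)
7 | tert-butyl (2S,3R)-3-[(tert-butyldimethylsilyl)oxy]-6-hydroxy-2-methylpiperidine-1-carboxylate (both C6 epimers) | C[C@H]1[C@H](O[Si](C)(C)C(C)(C)C)CCC(O)N1C(=O)OC(C)(C)C | intermediate
8 | tert-butyl (2S,3R)-3-[(tert-butyldimethylsilyl)oxy]-2-methyl-6-oxopiperidine-1-carboxylate | C[C@H]1[C@H](O[Si](C)(C)C(C)(C)C)CCC(=O)N1C(=O)OC(C)(C)C | intermediate
9 | 12-bromododec-1-ene | C=CCCCCCCCCCCBr | starting material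
10 | dodec-11-en-1-ylmagnesium bromide | C=CCCCCCCCCCC[Mg]Br | intermediate (not isolated)
11 | tert-butyl N-[(2S,3R)-3-[(tert-butyldimethylsilyl)oxy]-6-oxooctadec-17-en-2-yl]carbamate | C[C@H](NC(=O)OC(C)(C)C)[C@H](O[Si](C)(C)C(C)(C)C)CCC(=O)CCCCCCCCCCC=C | intermediate
12 | (2S,3R)-1-(tert-butoxycarbonyl)-3-[(tert-butyldimethylsilyl)oxy]-6-(dodec-11-en-1-yl)-2-methyl-2,3,4,5-tetrahydropyridin-1-ium | C[C@H]1[C@H](O[Si](C)(C)C(C)(C)C)CCC(CCCCCCCCCCC=C)=[N+]1C(=O)OC(C)(C)C | intermediate (not isolated)
13 | tert-butyl (2S,3R,6S)-3-[(tert-butyldimethylsilyl)oxy]-6-(dodec-11-en-1-yl)-2-methylpiperidine-1-carboxylate | C[C@H]1[C@H](O[Si](C)(C)C(C)(C)C)CC[C@H](CCCCCCCCCCC=C)N1C(=O)OC(C)(C)C | intermediate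
14 | tert-butyl (2S,3R,6S)-3-[(tert-butyldimethylsilyl)oxy]-2-methyl-6-(11-oxododecyl)piperidine-1-carboxylate | C[C@H]1[C@H](O[Si](C)(C)C(C)(C)C)CC[C@H](CCCCCCCCCCC(C)=O)N1C(=O)OC(C)(C)C | intermediate
15 | tert-butyl (2S,3R,6S)-3-hydroxy-2-methyl-6-(11-oxododecyl)piperidine-1-carboxylate | C[C@H]1[C@H](O)CC[C@H](CCCCCCCCCCC(C)=O)N1C(=O)OC(C)(C)C | intermediate
16 | prop-2-enoyl chloride (acryloyl chloride) | C=CC(=O)Cl | starting material
17 | tert-butyl (2S,3R,6S)-2-methyl-6-(11-oxododecyl)-3-(prop-2-enoyloxy)piperidine-1-carboxylate | C[C@H]1[C@H](OC(=O)C=C)CC[C@H](CCCCCCCCCCC(C)=O)N1C(=O)OC(C)(C)C | intermediate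
18 | 4-iodo-2-methoxyphenol | COc1cc(I)ccc1O | starting material
19 | tert-butyl (2S,3R,6S)-3-{[(2E)-3-(4-hydroxy-3-methoxyphenyl)prop-2-enoyl]oxy}-2-methyl-6-(11-oxododecyl)piperidine-1-carboxylate | C[C@H]1[C@H](OC(=O)/C=C/c2ccc(O)c(OC)c2)CC[C@H](CCCCCCCCCCC(C)=O)N1C(=O)OC(C)(C)C | intermediate
20 | (2S,3R,6S)-2-methyl-6-(11-oxododecyl)piperidin-3-yl (2E)-3-(4-hydroxy-3-methoxyphenyl)prop-2-enoate | COc1cc(/C=C/C(=O)O[C@@H]2CC[C@H](CCCCCCCCCCC(C)=O)N[C@H]2C)ccc1O | target

**Step count and risks**

Total step count: 12. Longest linear sequence: 12 steps (1 to 20).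

Steps most likely to fail:

Step 7. Hydride may be delivered to the wrong face of the iminium ion, or the Boc group may be lost under BF3, so that the allylic strain that controls the face disappears; direct reduction of the ketone before ring closure is a further risk. The fallback sets out from 7 and comes back at 13. Treatment of 7 with CF3CO2H in CH2Cl2 at 0 °C followed by K2CO3 would remove the Boc group and let the amino aldehyde condense to the cyclic imine (2S,3R)-3-[(tert-butyldimethylsilyl)oxy]-2-methyl-2,3,4,5-tetrahydropyridine F1, used at once. Addition of the Grignard reagent 10 (from 9 and Mg) with BF3·OEt2 in THF at −78 °C should occur axially on the half-chair that keeps the C2 methyl and C3 silyloxy groups equatorial, since without an N-acyl group there is no allylic strain. This would give the 2,6-trans amine (2S,3R,6S)-3-[(tert-butyldimethylsilyl)oxy]-6-(dodec-11-en-1-yl)-2-methylpiperidine F2, and Boc2O with Et3N in THF would return 13. Stereocontrol here rests on the carbon nucleophile entering last on a non-acylated imine instead of hydride entering last on an N-acyliminium ion.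

Step 11. Oxidative addition into the electron-rich iodophenol may be slow and palladium may precipitate; base-induced oxa-Michael addition of the phenol or thermal polymerization of the acrylate may also compete. The fallback sets out from 17 and comes back at 19. Olefin cross-metathesis of 17 with commercial 2-methoxy-4-vinylphenol (second-generation Grubbs catalyst, RuCl2(PCy3)(H2IMes)(=CHPh), CH2Cl2, 40 °C) would build the same (E)-cinnamate by closing the C=C bond instead, without base, halide or palladium. It makes no new compound: none F0.

Step 2. Chelation may be incomplete, giving poor facial selectivity at the carbinol carbon. The fallback sets out from 3 and comes back at 4. Reduction of 3 with an NADPH-dependent ketoreductase (alcohol dehydrogenase class), chosen from a screening panel for the (3R)-alcohol, with propan-2-ol as terminal reductant in aqueous buffer at 30 °C, would move stereocontrol from the substrate chelate to the enzyme active site. It makes no new compound: none F0.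

**Further compounds**

F1 | step 7 | (2S,3R)-3-[(tert-butyldimethylsilyl)oxy]-2-methyl-2,3,4,5-tetrahydropyridine | C[C@H]1[C@H](O[Si](C)(C)C(C)(C)C)CCC=N1
F2 | step 7 | (2S,3R,6S)-3-[(tert-butyldimethylsilyl)oxy]-6-(dodec-11-en-1-yl)-2-methylpiperidine | C[C@H]1[C@H](O[Si](C)(C)C(C)(C)C)CC[C@H](CCCCCCCCCCC=C)N1
F0 | step 11 | none | none
F0 | step 2 | none | none
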